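Answer 5 questions about 4 flasks that differ in temperature.

- which flask leads in amount of target, in percent of the substrate charged ("all alike" within 1.5 percentage points) (midnight / dawn / noon / winter / all alike)
- how much target is there at the end, in percent of the substrate charged: midnight
- how much target is there at the end, in percent of the substrate charged: dawn
- how much target is there at the end, in percent of the substrate charged: noon
- how much target is there at the end, in percent of the substrate charged: winter

| setting | Thursday's | Monday's | midnight | dawn | noon | winter |
|---|---|---|---|---|---|---|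
| substrate | 1.5 M | 1.5 M | 1.5 M | 1.5 M | 1.5 M | 1.5 M |
| partner | 1 M | 2.2 M | 1.50 M | 1.50 M | 1.50 M | 1.50 M |
| temperature | 15 °C | 42 °C | 50 °C | 35 °C | 20 °C | 65 °C |
| remark | run made earlier | run made earlier |  |  |  |  |
| time |  |  | 10 d | 10 d | 10 d | 10 d |



| run | time / d | target / % | substrate / % |
|---|---|---|---|
| Thursday's | 10.0 | 0.3 | 99.5 |
| Thursday's | 25.0 | 1.5 | 98.8 |
| Thursday's | 50.0 | 2.2 | 97.3 |
| Thursday's | 60.0 | 3.1 | 97.1 |
| Monday's | 3.00 | 12.2 | 87.3 |
| Monday's | 6.00 | 22.9 | 76.5 |
| Monday's | 10.0 | 35.9 | 64.2 |
| Monday's | 12.0 | 41.3 | 58.3 |

(each reading ± 0.3 percentage points)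

Read Monday's table row by row, and take from each row the clock constant: the natural logarithm of charged over remaining substrate, divided by time. The first row gives 0.0453 d⁻¹. The last gives 0.0450 d⁻¹. From its charge to the last row the partner, at one per target, falls from 2.2 M to 1.58 M, yet the constant holds. So read Monday's rate as plain first order in substrate and zero order in partner, with a rate-limiting step that comes before the partner enters.

Now read the columns against each other. In Monday's last row, target and substrate add up to 99.6%, so no side loss shows at 42 °C.

Integrate that rate: the substrate left is exp(−kt), and the target is what the substrate lost.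

Thursday's last row gives 4.90 × 10⁻⁴ d⁻¹, a reading that carries the scatter. Set the two constants on an Arrhenius line, and the slope gives 126 kJ mol⁻¹. Carry the line to 65 °C for the quantity to keep, the winter clock constant 1.19 d⁻¹. This is a reckoning of its own, made apart from the forecast. It gives 1.20% for noon, 14.0% for dawn, 77.3% for midnight and >99.9% for winter.

The forecast names winter as leader, with 77% for midnight, 14% for dawn, 1.2% for noon and 99.5% for winter. Its winter figure stands a little below the reckoning above, and it adds: “Winter should lead, unless an unseen loss appears at high temperature.”

The flasks give 74.0% for midnight, 14.0% for dawn, 1.27% for noon and 88.8% for winter, so winter leads.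

    substrate ⇌ tight pair (K = 0.0290, k = 0.00600 h⁻¹, Ea = 124 kJ mol⁻¹, ΔH = −40.0 kJ mol⁻¹)
    tight pair ⇌ loose pair (K = 0.400, k = 6.30 h⁻¹, Ea = 104 kJ mol⁻¹, ΔH = −23.0 kJ mol⁻¹)
    partner + tight pair → target (k = 250 M⁻¹ h⁻¹, Ea = 47.0 kJ mol⁻¹)
    partner + loose pair → isomer of the product (k = 730 M⁻¹ h⁻¹, Ea = 70.0 kJ mol⁻¹)
    (constants at 50 °C)

The winter clock allows 17.2 half-lives in 10 d, and the winter flask holds 0.0508% of its substrate at 10.0 d. Its target, though, stands 11 percentage points below the forecast, and the isomer of the product holds 11.2%. Now run the neighbour, the winter flask at 80 °C. The same line gives 8.06 d⁻¹, or 116 half-lives, and the neighbour keeps 0.016% of its substrate. It ends with less target than winter, 81.3%, beside 18.7% of the isomer of the product.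

(The runs were computed with made-up constants, noise included.)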